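**Retrosynthetic overview**
1. Lactone A and the C9 ketone are unmasked last from an isoxazoline (C9=N–O–C11) by N–O hydrogenolysis. The same hydrogenation saturates a butenolide to lactone B.
2. Lactone B comes from a vinylogous Mannich addition of 3-methyl-2-silyloxyfuran to a C3 N-acyliminium ion of the closed macrocycle.
3. Key disconnection: C9–C10 and O–C11 are made together by intramolecular nitrile oxide cycloaddition onto a (Z)-C10=C11 alkene, so the eleven-membered ring and the isoxazoline form in one operation.
4. C1–C12 comes from Michael addition of the N-(5-chloropentyl)-L-pyroglutamic acid dianion to a (2E,4Z)-dienoate. The C3 carboxyl sets C1, is then removed anodically, and C1 later resets C3.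
5. Ring order: pyrrolidinone (chiral pool) → macrocycle + isoxazoline → butenolide B → lactone B + lactone A.

Assumption: atom labels follow tuberostemonine numbering (N4; C1, C2, C3, C9a = pyrrolidinone; C5–C8 = chain; C9 = ketone; C10 bears the ethyl group; C11–C14 = lactone A; C18–C21 = lactone B), and the SMILES is read as the 1S,3S,10S,11R,12S,13S,18S,20S isomer.

**Step 1**
Reactants: 1 methyl L-pyroglutamate; 2 1-bromo-5-chloropentane
Product: 4 (S)-1-(5-chloropentyl)-5-oxopyrrolidine-2-carboxylic acid, via methyl ester 3 (not isolated)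
Conditions: NaH (1.0 equiv), DMF, 0 °C to rt; then LiOH, THF/H2O, rt; HCl work-up
Reagents that add atoms: lithium hydroxide, [Li+].[OH-]
Why: SN2 N-alkylation of the sodium lactamate takes place at the bromide end of 2 (bromide leaves far faster than chloride) and in-pot saponification frees the acid; C3 (S) is that of L-pyroglutamate, and using only one equivalent of base keeps it from enolising.

**Step 2**
Reactants: 5 (Z)-pent-2-en-1-ol; 6 methyl 2-(triphenylphosphoranylidene)propanoate
Product: 8 methyl (2E,4Z)-2-methylhepta-2,4-dienoate, via (Z)-pent-2-enal 7 (not isolated)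
Conditions: MnO2 (10 equiv), CH2Cl2, rt
Reagents that add atoms: none
Why: In this tandem allylic oxidation–Wittig olefination the isomerisation-prone (Z)-enal is trapped as it forms by the stabilised ylide, which builds C12=C13 E-selectively and leaves the Z geometry of C10=C11 untouched.

**Step 3**
Reactants: 4 (S)-1-(5-chloropentyl)-5-oxopyrrolidine-2-carboxylic acid; 8 methyl (2E,4Z)-2-methylhepta-2,4-dienoate
Product: 10 (2S,4S)-1-(5-chloropentyl)-4-[(2S,3S,4Z)-1-methoxy-2-methyl-1-oxohept-4-en-3-yl]-5-oxopyrrolidine-2-carboxylic acid, via dilithium dianion 9 (not isolated)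
Conditions: LiN(iPr)2 (2.1 equiv), THF, −78 to −30 °C; 8, −78 °C; AcOH, −78 °C
Reagents that add atoms: none
Why: This is a Michael (1,4-) addition of a carboxylate/lactam-enolate dianion: the solvated lithium carboxylate at C3 shields one enolate face (C1–C12 bond trans to C3, 1S), the lithium-bridged closed transition state of the ring-locked E(O)-enolate and the (E)-enoate favours 1,4- over 1,6-attack and the C1/C12 syn pair (12S), and cold protonation of the ester enolate anti to the lactam residue in its H12-eclipsed (A1,3-minimised) conformer gives 13S.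

**Step 4**
Reactants: 10 Michael adduct acid
Product: 12 methyl (2S,3S,4Z)-3-[(3S)-1-(5-chloropentyl)-5-methoxy-2-oxopyrrolidin-3-yl]-2-methylhept-4-enoate (both OMe epimers), via N-acyliminium ion 11 (not isolated)
Conditions: graphite anode and cathode, undivided cell, constant current, 2.5 F/mol, Et3N (0.2 equiv), MeOH, 0 °C
Reagents that add atoms: methanol, CO
Why: In this Hofer–Moest (non-Kolbe) anodic decarboxylation, two-electron oxidation of the α-amido carboxylate gives the nitrogen-stabilised cation, which methanol traps, while the isolated alkene, ester and chloride are not touched; C3 is deliberately erased after it has set C1, so the epimer mixture does not matter.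

**Step 5**
Reactants: 12 5-methoxylactam chloride
Product: 14 methyl (2S,3S,4Z)-3-[(3S)-5-methoxy-1-(5-nitropentyl)-2-oxopyrrolidin-3-yl]-2-methylhept-4-enoate, via primary iodide 13 (not isolated)
Conditions: NaNO2 (3 equiv), NaI (0.2 equiv), urea, DMSO, 40 °C
Reagents that add atoms: sodium nitrite, [Na+].[O-]N=O
Why: The Kornblum nitrite displacement runs through a catalytic Finkelstein iodide; SN2 at the primary carbon touches no stereocentre, and neutral DMSO leaves the N,O-acetal and the ester alone.

**Step 6**
Reactants: 14 nitro compound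
Product: 16 isoxazoline-bridged eleven-membered lactam (1S,10R,11R,12S,13S; C9=N–O–C11 bridge; ethyl and C12 cis on the isoxazoline; C3–OMe epimers; C12 carries CH(CH3)CO2Me), via nitrile oxide 15 (not isolated)
Conditions: PhNCO (4 equiv), Et3N (0.2 equiv), toluene, 80 °C, 14 added over 24 h, final 1 mM
Reagents that add atoms: none
Why: Proposed new method: Mukaiyama–Hoshino dehydration gives the nitrile oxide, whose intramolecular 1,3-dipolar cycloaddition (closest known type: macrocyclic nitrile oxide–olefin cyclisation of ω-nitroalkyl alkenes, here pushed to an eleven-membered ring on an unactivated Z-1,2-dialkyl alkene) closes the carbocycle and the isoxazoline together; suprafacial addition to the Z-alkene fixes C10/C11 as the syn-aldol pair, the oxygen terminus goes to the more hindered C11, A1,3 strain holds H12 in the alkene plane so that the dipole tethered through C1 adds to the face bearing C1 (the C11/C12 relation of the cis-lactone), and the two planar trans units (lactam and C=N) keep ring strain at a humulene-like level.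

**Step 7**
Reactants: 17 3-methylfuran-2(5H)-one
Product: 18 triisopropyl[(3-methylfuran-2-yl)oxy]silane
Conditions: iPr3SiOSO2CF3 (1.1 equiv), Et3N (1.3 equiv), CH2Cl2, 0 °C
Reagents that add atoms: triisopropylsilyl trifluoromethanesulfonate, CC(C)[Si](C(C)C)(C(C)C)OS(=O)(=O)C(F)(F)F
Why: Soft enolisation and O-silylation of the butenolide give the aromatic 2-silyloxyfuran, the standard γ-nucleophile for vinylogous Mannich reactions; no stereocentre is involved.

**Step 8**
Reactants: 16 isoxazoline-bridged lactam; 18 triisopropyl[(3-methylfuran-2-yl)oxy]silane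
Product: 20 C3-butenolide macrocycle (1S,3S,10R,11R,12S,13S,18S; C3 carries the 4-methyl-5-oxo-2,5-dihydrofuran-2-yl group), via N-acyliminium triflate 19 (not isolated)
Conditions: iPr3SiOSO2CF3 (0.2 equiv), CH2Cl2, −78 to −40 °C
Reagents that add atoms: none
Why: In this vinylogous Mannich (Mukaiyama-type) addition to an N-acyliminium ion, furan C5 attacks C3 from the face opposite C12 and the tether that hangs below N4 (3S, trans to the C1 substituent), and the usual staggered approach of 3-methyl-2-silyloxyfurans to five-membered acyliminium ions gives the threo (3S,18S) butenolide.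

**Step 9**
Reactants: 20 C3-butenolide macrocycle
Product: 22 target CNP0147860.1 (1S,3S,10S,11R,12S,13S,18S,20S), via hydroxy ketone ester 21 (not isolated)
Conditions: Raney Ni, H2 (3 atm), B(OH)3, MeOH/H2O 5:1, rt; filter; pyridinium p-toluenesulfonate (0.1 equiv), benzene, 50 °C
Reagents that add atoms: water, O
Why: Raney Ni hydrogenolysis of the isoxazoline N–O bond with boric-acid-buffered imine hydrolysis unmasks the syn β-hydroxy ketone without C10 epimerisation; the same hydrogenation adds H2 to the butenolide face anti to the C3 substituent (20S, cis-lactone B), and lactonisation of C11–OH onto the C14 ester occurs with retention to give the cis-C11/C12, trans-C12/C13 lactone A.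

**Compound list**
1 | methyl (S)-5-oxopyrrolidine-2-carboxylate | COC(=O)[C@@H]1CCC(=O)N1 | starting material
2 | 1-bromo-5-chloropentane | ClCCCCCBr | starting material
3 | methyl (S)-1-(5-chloropentyl)-5-oxopyrrolidine-2-carboxylate | ClCCCCCN1C(=O)CC[C@H]1C(=O)OC | intermediate
4 | (S)-1-(5-chloropentyl)-5-oxopyrrolidine-2-carboxylic acid | ClCCCCCN1C(=O)CC[C@H]1C(=O)O | intermediate
5 | (Z)-pent-2-en-1-ol | CC/C=C\CO | starting material
6 | methyl 2-(triphenylphosphoranylidene)propanoate | COC(=O)C(C)=P(c1ccccc1)(c1ccccc1)c1ccccc1 | starting material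
7 | (Z)-pent-2-enal | CC/C=C\C=O | intermediate
8 | methyl (2E,4Z)-2-methylhepta-2,4-dienoate | CC/C=C\C=C(/C)C(=O)OC | intermediate
9 | dilithium carboxylate/lactam-enolate dianion of 4 | [Li+].[Li+].ClCCCCCN1C([O-])=CC[C@H]1C(=O)[O-] | intermediate
10 | (2S,4S)-1-(5-chloropentyl)-4-[(2S,3S,4Z)-1-methoxy-2-methyl-1-oxohept-4-en-3-yl]-5-oxopyrrolidine-2-carboxylic acid | ClCCCCCN1C(=O)[C@@H](C[C@H]1C(=O)O)[C@@H]([C@H](C)C(=O)OC)/C=C\CC | intermediate
11 | C3 N-acyliminium ion from 10 | ClCCCCC[N+]1=CC[C@H](C1=O)[C@@H]([C@H](C)C(=O)OC)/C=C\CC | intermediate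
12 | methyl (2S,3S,4Z)-3-[(3S)-1-(5-chloropentyl)-5-methoxy-2-oxopyrrolidin-3-yl]-2-methylhept-4-enoate (OMe epimers) | ClCCCCCN1C(=O)[C@@H](CC1OC)[C@@H]([C@H](C)C(=O)OC)/C=C\CC | intermediate
13 | 5-iodopentyl analogue of 12 | ICCCCCN1C(=O)[C@@H](CC1OC)[C@@H]([C@H](C)C(=O)OC)/C=C\CC | intermediate
14 | methyl (2S,3S,4Z)-3-[(3S)-5-methoxy-1-(5-nitropentyl)-2-oxopyrrolidin-3-yl]-2-methylhept-4-enoate | [O-][N+](=O)CCCCCN1C(=O)[C@@H](CC1OC)[C@@H]([C@H](C)C(=O)OC)/C=C\CC | intermediate
15 | nitrile oxide from 14 | [O-][N+]#CCCCCN1C(=O)[C@@H](CC1OC)[C@@H]([C@H](C)C(=O)OC)/C=C\CC | intermediate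
16 | isoxazoline-bridged eleven-membered lactam (1S,10R,11R,12S,13S; C3–OMe epimers) | CC[C@@H]1C2=NO[C@@H]1[C@H]([C@H](C)C(=O)OC)[C@@H]1CC(OC)N(C1=O)CCCC2 | intermediate
17 | 3-methylfuran-2(5H)-one | CC1=CCOC1=O | starting material
18 | triisopropyl[(3-methylfuran-2-yl)oxy]silane | CC1=C(O[Si](C(C)C)(C(C)C)C(C)C)OC=C1 | intermediate
19 | macrocyclic C3 N-acyliminium triflate | CC[C@@H]1C2=NO[C@@H]1[C@H]([C@H](C)C(=O)OC)[C@@H]1CC=[N+](C1=O)CCCC2.[O-]S(=O)(=O)C(F)(F)F | intermediate
20 | C3-butenolide macrocycle (1S,3S,10R,11R,12S,13S,18S) | CC[C@@H]1C2=NO[C@@H]1[C@H]([C@H](C)C(=O)OC)[C@@H]1C[C@@H]([C@@H]3C=C(C)C(=O)O3)N(C1=O)CCCC2 | intermediate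
21 | C9-keto C11-hydroxy C14-methyl ester with lactone B saturated (1S,3S,10S,11R,12S,13S,18S,20S) | CC[C@@H]1C(=O)CCCCN2C(=O)[C@@H](C[C@H]2[C@@H]2C[C@H](C)C(=O)O2)[C@H]([C@H]1O)[C@H](C)C(=O)OC | intermediate
22 | CNP0147860.1 | CC[C@@H]1C(=O)CCCCN2C(=O)[C@@H](C[C@H]2[C@@H]2C[C@H](C)C(=O)O2)[C@@H]2[C@H]1OC(=O)[C@H]2C | target

**Step count**
Total steps: 9. Longest linear sequence: 7 (steps 1, 3, 4, 5, 6, 8, 9).

**Steps most likely to fail**

Step 6 is the most exposed. The slow medium-ring closure competes with furoxan dimerisation, with the fused ten-membered regioisomer (C9–C11, O–C10), and with attack on the other alkene face.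
- The fallback sets out from 14 and returns at 16 by changing the dipole.
- Me3SiCl and Et3N in toluene convert 14 into the trimethylsilyl nitronate F1. It cannot dimerise to a furoxan, so it can be heated at 0.01 M for days.
- Its intramolecular silyl nitronate–olefin cycloaddition gives the N-(trimethylsilyloxy)isoxazolidine F2 with the same suprafacial Z-alkene logic.
- p-Toluenesulfonic acid then expels the silanol to give 16.

Step 3 can fail through ε-deprotonation of the dienoate, through 1,6-addition, or through poor control at C13.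
- The fallback sets out from 4 (through dianion 9) and returns at 10. It takes the diene out of the acceptor and builds the Z-alkene afterwards.
- Ylide 6 and commercial 2,2-dimethoxyacetaldehyde give methyl (E)-4,4-dimethoxy-2-methylbut-2-enoate F3.
- Dianion 9 adds to it to give the acetal acid F4.
- Aqueous trifluoroacetic acid frees the aldehyde acid F5.
- Salt-free propylidene(triphenyl)phosphorane F6 (from propyltriphenylphosphonium bromide and NaN(SiMe3)2, 2.2 equiv) installs the Z-alkene of 10.

Step 8 can fail in face or threo selectivity on the rigid macrocycle, or through binding of the silyl triflate to the isoxazoline nitrogen.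
- The fallback sets out from 12 and returns at 20. It installs the lactone B unit before ring closure, so the free, branched C1 side chain is the only control element.
- 12 and 18 with iPr3SiOSO2CF3 (through ion 11) give the butenolide chloride F7.
- NaNO2 with catalytic NaI converts it through the iodide F8 into the nitro compound F9.
- PhNCO and Et3N under the dilution of step 6 generate the nitrile oxide F10, which cyclises to 20.

**Further compounds**
F1 | step 6 | trimethylsilyl nitronate of 14 | C[Si](C)(C)O[N+]([O-])=CCCCCN1C(=O)[C@@H](CC1OC)[C@@H]([C@H](C)C(=O)OC)/C=C\CC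
F2 | step 6 | N-(trimethylsilyloxy)isoxazolidine-bridged macrocycle (C9 unassigned) | CC[C@@H]1C2N(O[Si](C)(C)C)O[C@@H]1[C@H]([C@H](C)C(=O)OC)[C@@H]1CC(OC)N(C1=O)CCCC2
F3 | step 3 | methyl (E)-4,4-dimethoxy-2-methylbut-2-enoate | COC(=O)/C(C)=C/C(OC)OC
F4 | step 3 | C11 dimethyl acetal analogue of 10 | ClCCCCCN1C(=O)[C@@H](C[C@H]1C(=O)O)[C@@H]([C@H](C)C(=O)OC)C(OC)OC
F5 | step 3 | C11 aldehyde analogue of 10 | ClCCCCCN1C(=O)[C@@H](C[C@H]1C(=O)O)[C@@H]([C@H](C)C(=O)OC)C=O
F6 | step 3 | propylidene(triphenyl)phosphorane | CCC=P(c1ccccc1)(c1ccccc1)c1ccccc1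
F7 | step 8 | open-chain C3-butenolide chloride (1S,3S,12S,13S,18S) | ClCCCCCN1C(=O)[C@@H](C[C@H]1[C@@H]1C=C(C)C(=O)O1)[C@@H]([C@H](C)C(=O)OC)/C=C\CC
F8 | step 8 | 5-iodopentyl analogue of F7 | ICCCCCN1C(=O)[C@@H](C[C@H]1[C@@H]1C=C(C)C(=O)O1)[C@@H]([C@H](C)C(=O)OC)/C=C\CC
F9 | step 8 | 5-nitropentyl analogue of F7 | [O-][N+](=O)CCCCCN1C(=O)[C@@H](C[C@H]1[C@@H]1C=C(C)C(=O)O1)[C@@H]([C@H](C)C(=O)OC)/C=C\CC
F10 | step 8 | nitrile oxide from F9 | [O-][N+]#CCCCCN1C(=O)[C@@H](C[C@H]1[C@@H]1C=C(C)C(=O)O1)[C@@H]([C@H](C)C(=O)OC)/C=C\CC
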